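**Retrosynthetic overview**

- The target is read as (3R,4R,6R,10R,7E,11E). The strategy rests on its 1,2-dioxane ring (O1, O2, C3–C6): the methine C3 and the quaternary C6 carry cis carbon arms of different kind (C2 acid arm, C7 alkenyl arm), with the C4 ethyl group on the same face. These arms are the two ends of an opened C2=C7 etheno bridge.
- C7=C8 is disconnected by Julia–Kocienski olefination of a C6 aldehyde with a C8–C14 sulfone; C10 of the sulfone is set by Claisen chirality transfer.
- C1=C2 and C7=CH2 come from ring-opening cross-metathesis of 1,5-diethyl-2,3-dioxabicyclo[2.2.2]oct-7-ene with vinylboronic acid pinacol ester; the boryl carbon is then oxidised to the C1 acid.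
- The endoperoxide comes from singlet-oxygen [4+2] addition to (R)-1,5-diethylcyclohexa-1,3-diene anti to its ethyl group, so that C4 sets C3 and C6.
- Ring order: the carbocycle is made first (organocatalytic annulation), the 1,2-dioxane second (peroxide bridge across the diene); the carbocycle is then opened in the key step and no further ring is formed.

Key step: step 7

Remark: atoms are numbered C1 (carboxyl) to C14 along the chain, ring carbons C3–C6. The sense of induction in steps 1 and 12 is assigned from the usual shielding models; if rotation or Mosher analysis shows the opposite, the antipodal catalyst, equally available, is used.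

**Route**

Step 1
Reactants: 1 tert-butyl 3-oxobutanoate; 2 (E)-pent-2-enal
Product: 5 (S)-5-ethylcyclohex-2-en-1-one, via Michael adduct 3 (not isolated), via cyclic keto ester 4 (not isolated)
Conditions: (R)-2-[bis(3,5-bis(trifluoromethyl)phenyl)(trimethylsilyloxy)methyl]pyrrolidine (10 mol%), toluene, rt; then p-TsOH·H2O (20 mol%), 80 °C
Reagents that add atoms: none
Why: Iminium-activated Michael addition (diarylprolinol silyl ether catalysis) sets the ethyl-bearing centre by attack on the enal face left open by the silyloxydiarylmethyl group, and the acid then effects intramolecular aldol condensation, loss of isobutene and decarboxylation (Robinson-type annulation), which places the ring alkene on the side remote from the stereocentre without any regiochemical choice.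

Step 2
Reactants: 5 (S)-5-ethylcyclohex-2-en-1-one; 6 ethylmagnesium bromide
Product: 7 (5S)-1,5-diethylcyclohex-2-en-1-ol
Conditions: EtMgBr (1.2 equiv), Et2O, −78 → 0 °C; H2O
Reagents that add atoms: none
Why: Grignard 1,2-addition to the enone carbonyl in ether at low temperature; the carbinol centre forms as an epimer mixture that is erased in step 3.

Step 3
Reactants: 7 (5S)-1,5-diethylcyclohex-2-en-1-ol
Product: 8 (R)-3,5-diethylcyclohex-2-en-1-one
Conditions: pyridinium chlorochromate [C5H5NH][CrO3Cl] (2 equiv), 4 Å sieves, CH2Cl2, rt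
Reagents that add atoms: pyridinium chlorochromate, [O-][Cr](=O)(=O)Cl.c1cc[nH+]cc1
Why: Babler–Dauben oxidative 1,3-transposition, in which the tertiary allylic chromate ester undergoes [3,3] shift and the secondary allylic chromate is oxidised to the enone; the ethyl-bearing centre is not touched.

Step 4
Reactants: 8 (R)-3,5-diethylcyclohex-2-en-1-one
Product: 9 N'-[(5R)-3,5-diethylcyclohex-2-en-1-ylidene]-4-methylbenzenesulfonohydrazide
Conditions: TsNHNH2 (1.05 equiv), MeOH, rt
Reagents that add atoms: 4-methylbenzenesulfonohydrazide, Cc1ccc(cc1)S(=O)(=O)NN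
Why: Hydrazone condensation at the ketone; the β,β-disubstituted enone resists competing conjugate addition of the hydrazide.

Step 5
Reactants: 9 N'-[(5R)-3,5-diethylcyclohex-2-en-1-ylidene]-4-methylbenzenesulfonohydrazide
Product: 11 (R)-1,5-diethylcyclohexa-1,3-diene, via dienyllithium 10 (not isolated)
Conditions: LiN(iPr)2 (3 equiv), THF, −78 → 0 °C; H2O at 0 °C once N2 evolution ends
Reagents that add atoms: none
Why: Shapiro reaction of an enone tosylhydrazone with a lithium amide, which removes the α'-proton, expels sulfinate and N2 and gives the homoannular 1,3-diene on protonation of the dienyllithium; the stereocentre takes no part, and a short reaction time at 0 °C limits base-induced isomerisation of the diene.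

Step 6
Reactants: 11 (R)-1,5-diethylcyclohexa-1,3-diene
Product: 12 (1R,4S,5R)-1,5-diethyl-2,3-dioxabicyclo[2.2.2]oct-7-ene
Conditions: O2, 5,10,15,20-tetraphenylporphyrin (0.5 mol%), visible light, CH2Cl2, −78 °C; chromatography on neutral silica
Reagents that add atoms: dioxygen, O=O
Why: Dye-sensitised [4+2] cycloaddition of singlet oxygen to the s-cis diene, expected mainly on the face anti to the C5 ethyl group, so that this centre sets both bridgeheads and the ethyl group ends syn to the etheno bridge; the minor syn adduct is removed by chromatography.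

Step 7
Reactants: 12 (1R,4S,5R)-1,5-diethyl-2,3-dioxabicyclo[2.2.2]oct-7-ene; 13 vinylboronic acid pinacol ester
Product: 14 2-[(E)-2-[(3S,4R,6R)-6-ethenyl-4,6-diethyl-1,2-dioxan-3-yl]ethenyl]-4,4,5,5-tetramethyl-1,3,2-dioxaborolane
Conditions: RuCl2(H2IMes)(=CH-C6H4-2-OiPr), the second-generation Hoveyda–Grubbs catalyst (5 mol% in two portions), 13 (4 equiv), CH2Cl2 (0.02 M), 40 °C, argon
Reagents that add atoms: none
Why: Proposed new method: ring-opening cross-metathesis has not been shown on a 2,3-dioxabicyclo[2.2.2]octene, the closest known reactions being ring-opening cross-metathesis of bicyclo[2.2.2]octenes and 7-oxanorbornenes, cross-metathesis of this vinylboronate with terminal alkenes, and ruthenium metathesis run beside dialkyl peroxides. A ruthenium methylidene adds across the strained C2=C7 bridge (target numbering) by [2+2] cycloaddition and cycloreversion with the metal on C2, so that C7 becomes a terminal methylidene, and the C2 alkylidene is then capped by 13 to give the (E)-alkenylboronate and a new methylidene that carries the chain; the bonds formed are C1=C2 and C7=CH2. No ring is closed: the carbocycle opens, the 1,2-dioxane persists, and re-closure of the cis arms would rebuild the strained bicycle. No stereocentre is formed, C3, C4 and C6 are untouched, and the E geometry follows from the size of the pinacolboryl group in the metallacyclobutane. The step needs regioselective opening (metal on C2, not C7), which the quaternary, neopentyl-like bridgehead C6 next to C7 should secure, and chemoselectivity for C=C over O–O, for which a phosphine-free carbene of divalent ruthenium is chosen because phosphine complexes of divalent ruthenium isomerise bicyclic endoperoxides. Dilution and excess 13 hold back oligomerisation, and any 3,6-divinyl dioxane formed by methylidene capping re-enters through cross-metathesis at its unhindered C3 vinyl group.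

Step 8
Reactants: 14 2-[(E)-2-[(3S,4R,6R)-6-ethenyl-4,6-diethyl-1,2-dioxan-3-yl]ethenyl]-4,4,5,5-tetramethyl-1,3,2-dioxaborolane
Product: 16 2-[(3R,4R,6R)-6-ethenyl-4,6-diethyl-1,2-dioxan-3-yl]acetaldehyde, via enol borate 15 (not isolated)
Conditions: Me3NO (anhydrous, 2 equiv), THF, rt → 45 °C; then pH 7 phosphate buffer, 0 °C; used crude
Reagents that add atoms: trimethylamine N-oxide, C[N+](C)(C)[O-]
Why: Amine-oxide oxidation of the C–B bond (1,2-shift of the alkenyl group from boron to oxygen with retention) gives the enol borate, which is hydrolysed at neutral pH to the aldehyde, so the β-peroxy aldehyde never meets a strong base and the peroxide and vinyl group are left alone.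

Step 9
Reactants: 16 2-[(3R,4R,6R)-6-ethenyl-4,6-diethyl-1,2-dioxan-3-yl]acetaldehyde
Product: 17 2-[(3R,4R,6R)-6-ethenyl-4,6-diethyl-1,2-dioxan-3-yl]acetic acid
Conditions: NaClO2, NaH2PO4, 2-methylbut-2-ene, tBuOH/H2O, 0 °C
Reagents that add atoms: sodium chlorite, [Na+].[O-]Cl=O
Why: Pinnick oxidation under buffered, mildly acidic conditions with an alkene scavenger for hypochlorous acid, which tolerates the peroxide and the vinyl group and avoids enolisation next to the peroxide-bearing carbon.

Step 10
Reactants: 17 2-[(3R,4R,6R)-6-ethenyl-4,6-diethyl-1,2-dioxan-3-yl]acetic acid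
Product: 18 methyl 2-[(3R,4R,6R)-6-ethenyl-4,6-diethyl-1,2-dioxan-3-yl]acetate
Conditions: MeI, KHCO3, DMF, rt
Reagents that add atoms: iodomethane, CI
Why: SN2 O-alkylation of the carboxylate under hydrogen carbonate, a base too weak to trigger β-elimination of the peroxide.

Step 11
Reactants: 18 methyl 2-[(3R,4R,6R)-6-ethenyl-4,6-diethyl-1,2-dioxan-3-yl]acetate
Product: 20 methyl 2-[(3R,4R,6R)-4,6-diethyl-6-formyl-1,2-dioxan-3-yl]acetate, via ozonide 19 (not isolated)
Conditions: O3, CH2Cl2, −78 °C; then Me2S, −78 °C → rt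
Reagents that add atoms: ozone, [O-][O+]=O
Why: Ozonolysis of the only C=C bond with dimethyl sulfide work-up, which spares the dialkyl peroxide; the aldehyde sits on quaternary C6 and therefore cannot fragment in the Kornblum–DeLaMare manner.

Step 12
Reactants: 2 (E)-pent-2-enal; 21 diethylzinc
Product: 22 (3R,4E)-hept-4-en-3-ol
Conditions: Et2Zn (1.5 equiv), (2R)-(+)-3-exo-morpholinoisoborneol (4 mol%), hexane/toluene, 0 °C; then 1 M HCl, 0 °C
Reagents that add atoms: none
Why: Amino-alcohol-catalysed enantioselective 1,2-addition of diethylzinc to the enal (Noyori type), using the antipode of the ligand that gives (S)-1-phenylpropan-1-ol from benzaldehyde, so that ethyl is delivered to the Re face and the (R)-carbinol results.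

Step 13
Reactants: 22 (3R,4E)-hept-4-en-3-ol; 23 2-methoxypropene
Product: 25 (4R,5E)-4-ethyloct-5-en-2-one, via allyl isopropenyl ether 24 (not isolated)
Conditions: 2-methoxypropene (5 equiv), 2,4-dinitrophenol (2 mol%), toluene, sealed tube, 130 °C
Reagents that add atoms: none
Why: Acid-catalysed exchange gives the allyl isopropenyl ether, which undergoes Claisen rearrangement (Saucy–Marbet variant) through a chair transition state with the ethyl group equatorial, transferring the carbinol chirality to C10 (R) and giving the (E)-alkene.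

Step 14
Reactants: 25 (4R,5E)-4-ethyloct-5-en-2-one
Product: 26 (4R,5E)-4-ethyloct-5-en-2-ol
Conditions: NaBH4, MeOH, 0 °C
Reagents that add atoms: none
Why: Borohydride reduction of the ketone; the new carbinol centre is an epimer mixture, which does not matter because this carbon later becomes the sulfonyl carbanion.

Step 15
Reactants: 26 (4R,5E)-4-ethyloct-5-en-2-ol
Product: 27 5-{[(4R,5E)-4-ethyloct-5-en-2-yl]sulfanyl}-1-phenyl-1H-tetrazole
Conditions: 1-phenyl-1H-tetrazole-5-thiol, PPh3, diisopropyl azodicarboxylate, THF, 0 °C → rt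
Reagents that add atoms: 1-phenyl-1H-tetrazole-5-thiol, Sc1nnnn1-c1ccccc1
Why: Mitsunobu thioetherification of the secondary alcohol with the acidic tetrazole thiol (SN2 with inversion at a centre that does not appear in the target).

Step 16
Reactants: 27 5-{[(4R,5E)-4-ethyloct-5-en-2-yl]sulfanyl}-1-phenyl-1H-tetrazole
Product: 29 5-{[(4R,5E)-4-ethyloct-5-en-2-yl]sulfonyl}-1-phenyl-1H-tetrazole, via sulfoxide 28 (not isolated)
Conditions: (NH4)6Mo7O24·4H2O (10 mol%), 30% H2O2, EtOH, 0 °C → rt
Reagents that add atoms: hydrogen peroxide, OO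
Why: Molybdate-catalysed oxidation of sulfide to sulfone through the sulfoxide, chemoselective over the 1,2-disubstituted alkene.

Step 17
Reactants: 20 methyl 2-[(3R,4R,6R)-4,6-diethyl-6-formyl-1,2-dioxan-3-yl]acetate; 29 5-{[(4R,5E)-4-ethyloct-5-en-2-yl]sulfonyl}-1-phenyl-1H-tetrazole
Product: 30 methyl 2-[(3R,4R,6R)-4,6-diethyl-6-[(1E,4R,5E)-4-ethyl-2-methylocta-1,5-dien-1-yl]-1,2-dioxan-3-yl]acetate
Conditions: 29 (1.3 equiv), KN(SiMe3)2 (1.25 equiv), DME, −78 °C, 30 min; then 20, −78 °C → rt; H2O; E/Z separation on AgNO3-impregnated silica if needed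
Reagents that add atoms: none
Why: Julia–Kocienski olefination, in which the premetalated secondary sulfone adds to the non-enolisable aldehyde and Smiles rearrangement with loss of SO2 and the tetrazololate forms C7=C8, the bulky quaternary C6 being expected to end trans to the C9 chain (E); premetalation leaves no free amide base to attack the β-peroxy ester.

Step 18
Reactants: 30 methyl 2-[(3R,4R,6R)-4,6-diethyl-6-[(1E,4R,5E)-4-ethyl-2-methylocta-1,5-dien-1-yl]-1,2-dioxan-3-yl]acetate
Product: 31 2-[(3R,4R,6R)-4,6-diethyl-6-[(1E,4R,5E)-4-ethyl-2-methylocta-1,5-dien-1-yl]-1,2-dioxan-3-yl]acetic acid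
Conditions: LiOH (3 equiv), THF/H2O 3:1, 0 °C → rt; then 1 M HCl to pH 3, 0 °C
Reagents that add atoms: lithium hydroxide, [Li+].[OH-]
Why: Saponification at low temperature followed by mild acidification, where hydroxide attack at the ester carbonyl should outrun removal of a C2 proton, so the β-peroxy acid is released without opening the dioxane.

**Compound list**

1 | tert-butyl 3-oxobutanoate | CC(=O)CC(=O)OC(C)(C)C | starting material
2 | (E)-pent-2-enal | CC/C=C/C=O | starting material
3 | tert-butyl (3S)-2-acetyl-3-ethyl-5-oxopentanoate (C2 epimers) | CC[C@@H](CC=O)C(C(C)=O)C(=O)OC(C)(C)C | intermediate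
4 | tert-butyl (6S)-6-ethyl-2-oxocyclohex-3-ene-1-carboxylate (C1 epimers) | O=C1C=CC[C@H](CC)C1C(=O)OC(C)(C)C | intermediate
5 | (S)-5-ethylcyclohex-2-en-1-one | O=C1C=CC[C@H](CC)C1 | intermediate
6 | ethylmagnesium bromide | CC[Mg]Br | starting material
7 | (5S)-1,5-diethylcyclohex-2-en-1-ol (C1 epimers) | CCC1(O)C=CC[C@H](CC)C1 | intermediate
8 | (R)-3,5-diethylcyclohex-2-en-1-one | O=C1C=C(CC)C[C@@H](CC)C1 | intermediate
9 | N'-[(5R)-3,5-diethylcyclohex-2-en-1-ylidene]-4-methylbenzenesulfonohydrazide | Cc1ccc(cc1)S(=O)(=O)NN=C1C=C(CC)C[C@@H](CC)C1 | intermediate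
10 | [(3R)-3,5-diethylcyclohexa-1,5-dien-1-yl]lithium | [Li]C1=C[C@H](CC)CC(CC)=C1 | intermediate
11 | (R)-1,5-diethylcyclohexa-1,3-diene | CCC1=CC=C[C@H](CC)C1 | intermediate
12 | (1R,4S,5R)-1,5-diethyl-2,3-dioxabicyclo[2.2.2]oct-7-ene (ethyl on C5 syn to the etheno bridge) | C1=C[C@@]2(CC)C[C@@H](CC)[C@@H]1OO2 | intermediate
13 | vinylboronic acid pinacol ester (2-ethenyl-4,4,5,5-tetramethyl-1,3,2-dioxaborolane) | C=CB1OC(C)(C)C(C)(C)O1 | starting material
14 | 2-[(E)-2-[(3S,4R,6R)-6-ethenyl-4,6-diethyl-1,2-dioxan-3-yl]ethenyl]-4,4,5,5-tetramethyl-1,3,2-dioxaborolane | C=C[C@@]1(CC)C[C@@H](CC)[C@@H](/C=C/B2OC(C)(C)C(C)(C)O2)OO1 | intermediate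
15 | 2-{[(E)-2-[(3S,4R,6R)-6-ethenyl-4,6-diethyl-1,2-dioxan-3-yl]ethenyl]oxy}-4,4,5,5-tetramethyl-1,3,2-dioxaborolane (enol borate) | C=C[C@@]1(CC)C[C@@H](CC)[C@@H](/C=C/OB2OC(C)(C)C(C)(C)O2)OO1 | intermediate
16 | 2-[(3R,4R,6R)-6-ethenyl-4,6-diethyl-1,2-dioxan-3-yl]acetaldehyde | C=C[C@@]1(CC)C[C@@H](CC)[C@@H](CC=O)OO1 | intermediate
17 | 2-[(3R,4R,6R)-6-ethenyl-4,6-diethyl-1,2-dioxan-3-yl]acetic acid | C=C[C@@]1(CC)C[C@@H](CC)[C@@H](CC(=O)O)OO1 | intermediate
18 | methyl 2-[(3R,4R,6R)-6-ethenyl-4,6-diethyl-1,2-dioxan-3-yl]acetate | C=C[C@@]1(CC)C[C@@H](CC)[C@@H](CC(=O)OC)OO1 | intermediate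
19 | methyl 2-[(3R,4R,6R)-4,6-diethyl-6-(1,2,4-trioxolan-3-yl)-1,2-dioxan-3-yl]acetate (ozonide, epimers at the trioxolane carbon) | C1(OCOO1)[C@@]2(CC)C[C@@H](CC)[C@@H](CC(=O)OC)OO2 | intermediate
20 | methyl 2-[(3R,4R,6R)-4,6-diethyl-6-formyl-1,2-dioxan-3-yl]acetate | O=C[C@@]1(CC)C[C@@H](CC)[C@@H](CC(=O)OC)OO1 | intermediate
21 | diethylzinc | CC[Zn]CC | starting material
22 | (3R,4E)-hept-4-en-3-ol | CC[C@@H](O)/C=C/CC | intermediate
23 | 2-methoxypropene | COC(C)=C | starting material
24 | (3R,4E)-3-(prop-1-en-2-yloxy)hept-4-ene | CC[C@@H](OC(C)=C)/C=C/CC | intermediate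
25 | (4R,5E)-4-ethyloct-5-en-2-one | CC/C=C/[C@H](CC)CC(C)=O | intermediate
26 | (4R,5E)-4-ethyloct-5-en-2-ol (C2 epimers) | CC/C=C/[C@H](CC)CC(C)O | intermediate
27 | 5-{[(4R,5E)-4-ethyloct-5-en-2-yl]sulfanyl}-1-phenyl-1H-tetrazole (C2 epimers) | CC/C=C/[C@H](CC)CC(C)Sc1nnnn1-c1ccccc1 | intermediate
28 | 5-{[(4R,5E)-4-ethyloct-5-en-2-yl]sulfinyl}-1-phenyl-1H-tetrazole (isomer mixture) | CC/C=C/[C@H](CC)CC(C)S(=O)c1nnnn1-c1ccccc1 | intermediate
29 | 5-{[(4R,5E)-4-ethyloct-5-en-2-yl]sulfonyl}-1-phenyl-1H-tetrazole (C2 epimers) | CC/C=C/[C@H](CC)CC(C)S(=O)(=O)c1nnnn1-c1ccccc1 | intermediate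
30 | methyl 2-[(3R,4R,6R)-4,6-diethyl-6-[(1E,4R,5E)-4-ethyl-2-methylocta-1,5-dien-1-yl]-1,2-dioxan-3-yl]acetate | CC/C=C/[C@H](CC)C/C(C)=C/[C@@]1(CC)C[C@@H](CC)[C@@H](CC(=O)OC)OO1 | intermediate
31 | 2-[(3R,4R,6R)-4,6-diethyl-6-[(1E,4R,5E)-4-ethyl-2-methylocta-1,5-dien-1-yl]-1,2-dioxan-3-yl]acetic acid | CC/C=C/[C@H](CC)C/C(C)=C/[C@@]1(CC)C[C@@H](CC)[C@@H](CC(=O)O)OO1 | target

**Step count**

Total step count: 18. Longest linear sequence: 13 steps (steps 1–11, 17, 18); the sulfone branch is steps 12–16.

**Steps most likely to fail**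

Step 7. Three processes may defeat it: the ruthenium carbene may be consumed by the O–O bond (isomerisation of 12 instead of metathesis); the bridge may open with the boryl carbon on C7 or on both ends; or the opened alkylidene may oligomerise. The fallback tells the arms apart by oxidative cleavage and a hindrance-controlled Wittig reaction, using known chemistry. It sets out from 12. OsO4 (cat.) with N-methylmorpholine N-oxide in acetone/water dihydroxylates the etheno bridge, a reaction known for bicyclic endoperoxides, to give (1R,4S,5R)-1,5-diethyl-2,3-dioxabicyclo[2.2.2]octane-7,8-diol F1 (cis-diol; either facial isomer serves). NaIO4 in THF/pH 7 buffer cleaves it to (3S,4R,6R)-4,6-diethyl-1,2-dioxane-3,6-dicarbaldehyde F2. One equivalent of Ph3P=CHOMe (from the phosphonium chloride and KN(SiMe3)2, THF, −78 °C) should homologate only the formyl group on the C3 methine, the one on quaternary C6 being neopentyl-like, to give (3S,4R,6R)-4,6-diethyl-3-(2-methoxyethenyl)-1,2-dioxane-6-carbaldehyde F3. Pyridinium chlorochromate [C5H5NH][CrO3Cl] in CH2Cl2 then oxidises the enol ether directly to the methyl ester, which is 20; the route is rejoined there and steps 8–11 are bypassed. The price is that F2 is an α-peroxy aldehyde with a hydrogen on C3 and is prone to base-induced fragmentation, which is why this is not the main line.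

Step 17. The tertiary sulfonyl carbanion may add only sluggishly to the neopentyl aldehyde, the elimination may give incomplete E selectivity for the trisubstituted alkene, and base may open the dioxane by β-elimination from the ester. The fallback is a stepwise Horner–Wittig olefination in which the alkene geometry is fixed by separating diastereomers rather than by kinetic selectivity. It sets out from 26 and 20. MsCl/Et3N converts 26 into (4R,5E)-4-ethyloct-5-en-2-yl methanesulfonate F4. LiPPh2 in THF followed by H2O2 gives [(4R,5E)-4-ethyloct-5-en-2-yl]diphenylphosphine oxide F5. Lithiation (n-BuLi, THF, −78 °C) and addition to 20 gives β-hydroxy phosphine oxides, which are separated by chromatography. The isomer with the C7/C8 relative configuration that places C6 and the C8 methyl group cis on syn-elimination is methyl 2-[(3R,4R,6R)-6-[(4R,5E)-2-(diphenylphosphoryl)-4-ethyl-1-hydroxy-2-methyloct-5-en-1-yl]-4,6-diethyl-1,2-dioxan-3-yl]acetate F6 (or its C7,C8-bis-epimer, which eliminates to the same alkene). NaH in DMF at 0 °C effects stereospecific syn-elimination of diphenylphosphinate and returns the route at 30.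

Step 6. Facial discrimination by the single ethyl group may be poor (attack syn to ethyl), ene hydroperoxidation may compete, and the bridgehead C–H next to the peroxide makes the adduct base-sensitive. The fallback replaces reliance on selectivity by a separate-and-recycle loop. It sets out from the syn adduct that step 6 forms from 11 beside 12, (1S,4R,5R)-1,5-diethyl-2,3-dioxabicyclo[2.2.2]oct-7-ene F7, which is separated by chromatography. Thiourea in MeOH reduces it to (1S,4R,5R)-1,5-diethylcyclohex-2-ene-1,4-diol F8. Low-valent titanium (TiCl3/LiAlH4, THF, reflux) brings about the known reductive 1,4-elimination of 2-ene-1,4-diols to 1,3-dienes and regenerates 11 with the ethyl-bearing centre intact; the route is rejoined at 11 and the material is photooxygenated again.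

**Further compounds**

F1 | step 7 | (1R,4S,5R)-1,5-diethyl-2,3-dioxabicyclo[2.2.2]octane-7,8-diol (cis-diol, hydroxyls drawn anti to the peroxide bridge) | O[C@H]1[C@@H](O)[C@@]2(CC)C[C@@H](CC)[C@@H]1OO2
F2 | step 7 | (3S,4R,6R)-4,6-diethyl-1,2-dioxane-3,6-dicarbaldehyde | O=C[C@@]1(CC)C[C@@H](CC)[C@@H](C=O)OO1
F3 | step 7 | (3S,4R,6R)-4,6-diethyl-3-(2-methoxyethenyl)-1,2-dioxane-6-carbaldehyde (E/Z mixture) | O=C[C@@]1(CC)C[C@@H](CC)[C@@H](C=COC)OO1
F4 | step 17 | (4R,5E)-4-ethyloct-5-en-2-yl methanesulfonate (C2 epimers) | CC/C=C/[C@H](CC)CC(C)OS(C)(=O)=O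
F5 | step 17 | [(4R,5E)-4-ethyloct-5-en-2-yl]diphenylphosphine oxide (C2 epimers) | CC/C=C/[C@H](CC)CC(C)P(=O)(c1ccccc1)c1ccccc1
F6 | step 17 | methyl 2-[(3R,4R,6R)-6-[(4R,5E)-2-(diphenylphosphoryl)-4-ethyl-1-hydroxy-2-methyloct-5-en-1-yl]-4,6-diethyl-1,2-dioxan-3-yl]acetate (diastereomer that eliminates to the 7E alkene) | CC/C=C/[C@H](CC)C[C@](C)(P(=O)(c1ccccc1)c1ccccc1)[C@@H](O)[C@@]1(CC)C[C@@H](CC)[C@@H](CC(=O)OC)OO1
F7 | step 6 | (1S,4R,5R)-1,5-diethyl-2,3-dioxabicyclo[2.2.2]oct-7-ene (syn adduct) | C1=C[C@]2(CC)C[C@@H](CC)[C@H]1OO2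
F8 | step 6 | (1S,4R,5R)-1,5-diethylcyclohex-2-ene-1,4-diol | O[C@@]1(CC)C[C@@H](CC)[C@@H](O)C=C1
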